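**Retrosynthetic overview**
- Ring C is the only ring that is built, and it is closed last: the C3–C4 bond is formed by rhodium-catalysed enantioselective 6-endo hydroacylation of aldehyde 23, which also sets C2.
- The enabling feature is the 1,1-disubstituted enol ether O1–C2(aryl)=C3H2 held on ring A ortho to the C4 formyl group, with the C5 methoxy oxygen on the other flank.
- The enol ether comes from titanium methylenation of aryl ester 20 (bromophenol 15 + ring B acid 18); the formyl group comes from the aryl bromide by Br/Li exchange.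
- The side-chain stereocentre is set by Evans alkylation with prenyl bromide; ester plus MeMgBr gives the tertiary alcohol.
- Rings A and B are bought as arenes (2,4-dihydroxy-6-methoxybenzaldehyde, whose CHO becomes the benzylic CH2, and 2,4-dihydroxybenzoic acid).

Key step: step 15

Assumption: the sense of induction of the rhodium–bisphosphine catalyst on aryl 1-arylvinyl ethers is not known in advance; it is checked on a model aldehyde without the side chain, and the enantiomer of DTBM-SEGPHOS is chosen so that 24 is formed.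
Remark: imide 4 is taken as a catalogue reagent; it is otherwise one N-acylation away from (S)-4-benzyloxazolidin-2-one.

**Step 1**
Reactants: 1 2,4-dihydroxy-6-methoxybenzaldehyde
Product: 2 2-hydroxy-6-methoxy-4-(methoxymethoxy)benzaldehyde
Conditions: MOMCl (1.05 equiv), iPr2NEt, CH2Cl2, 0 °C
Reagents that add atoms: chloromethyl methyl ether, COCCl
Why: The 2-hydroxyl is tied up in a hydrogen bond to the formyl group, so Williamson-type O-alkylation should take the free, more acidic 4-hydroxyl.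

**Step 2**
Reactants: 2 2-hydroxy-6-methoxy-4-(methoxymethoxy)benzaldehyde
Product: 3 2-methoxy-4-(methoxymethoxy)-6-(triisopropylsilyloxy)benzaldehyde
Conditions: TIPSCl, imidazole, DMF, 40 °C
Reagents that add atoms: triisopropylsilyl chloride, CC(C)[Si](Cl)(C(C)C)C(C)C
Why: Imidazole-promoted silylation of the remaining phenol; the bulky, non-coordinating silyl ether is chosen to survive to step 16 and to shield the neighbouring ring position in step 9.

**Step 3**
Reactants: 4 (4S)-4-benzyl-3-(chloroacetyl)-1,3-oxazolidin-2-one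
Product: 5 diethyl {2-[(4S)-4-benzyl-2-oxo-1,3-oxazolidin-3-yl]-2-oxoethyl}phosphonate
Conditions: P(OEt)3 (neat), 140 °C
Reagents that add atoms: triethyl phosphite, CCOP(OCC)OCC
Why: Michaelis–Arbuzov reaction of the α-chloro imide, driven by loss of chloroethane.

**Step 4**
Reactants: 3 2-methoxy-4-(methoxymethoxy)-6-(triisopropylsilyloxy)benzaldehyde; 5 diethyl {2-[(4S)-4-benzyl-2-oxo-1,3-oxazolidin-3-yl]-2-oxoethyl}phosphonate
Product: 6 (4S)-4-benzyl-3-{(2E)-3-[2-methoxy-4-(methoxymethoxy)-6-(triisopropylsilyloxy)phenyl]prop-2-enoyl}-1,3-oxazolidin-2-one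
Conditions: LiCl, iPr2NEt, MeCN, rt
Reagents that add atoms: none
Why: Horner–Wadsworth–Emmons olefination under Masamune–Roush conditions, which should give the E-enoyl imide and attaches the auxiliary in the same operation.

**Step 5**
Reactants: 6 (4S)-4-benzyl-3-{(2E)-3-[2-methoxy-4-(methoxymethoxy)-6-(triisopropylsilyloxy)phenyl]prop-2-enoyl}-1,3-oxazolidin-2-one
Product: 7 (4S)-4-benzyl-3-{3-[2-methoxy-4-(methoxymethoxy)-6-(triisopropylsilyloxy)phenyl]propanoyl}-1,3-oxazolidin-2-one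
Conditions: H2 (1 atm), Pd/C (10 %), EtOAc, rt
Reagents that add atoms: none
Why: Heterogeneous hydrogenation of the conjugated alkene; no other reducible group is present at this stage.

**Step 6**
Reactants: 7 (4S)-4-benzyl-3-{3-[2-methoxy-4-(methoxymethoxy)-6-(triisopropylsilyloxy)phenyl]propanoyl}-1,3-oxazolidin-2-one
Product: 9 (4S)-4-benzyl-3-[(2S)-2-{[2-methoxy-4-(methoxymethoxy)-6-(triisopropylsilyloxy)phenyl]methyl}-5-methylhex-4-enoyl]-1,3-oxazolidin-2-one, via sodium Z-enolate 8 (not isolated)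
Conditions: NaN(SiMe3)2, THF, −78 °C; prenyl bromide, −78 → −40 °C
Reagents that add atoms: 1-bromo-3-methylbut-2-ene, CC(C)=CCBr
Why: Evans asymmetric alkylation, in which the benzyl group of the (4S)-auxiliary blocks one face of the chelated Z-enolate so that prenyl bromide adds from the other face and sets the (2S) centre.

**Step 7**
Reactants: 9 (4S)-4-benzyl-3-[(2S)-2-{[2-methoxy-4-(methoxymethoxy)-6-(triisopropylsilyloxy)phenyl]methyl}-5-methylhex-4-enoyl]-1,3-oxazolidin-2-one
Product: 10 methyl (2S)-2-{[2-methoxy-4-(methoxymethoxy)-6-(triisopropylsilyloxy)phenyl]methyl}-5-methylhex-4-enoate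
Conditions: MeMgBr (1.5 equiv), MeOH/CH2Cl2, 0 °C; H2O work-up
Reagents that add atoms: methanol, CO (delivered as MeOMgBr, CO[Mg]Br)
Why: Transesterification with methoxymagnesium bromide attacks the exocyclic acyl group selectively and is mild enough to leave the α-centre and the aryl silyl ether alone.

**Step 8**
Reactants: 10 methyl (2S)-2-{[2-methoxy-4-(methoxymethoxy)-6-(triisopropylsilyloxy)phenyl]methyl}-5-methylhex-4-enoate
Product: 12 (3S)-3-{[2-methoxy-4-(methoxymethoxy)-6-(triisopropylsilyloxy)phenyl]methyl}-2,6-dimethylhept-5-en-2-ol, via methyl ketone 11 (not isolated)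
Conditions: MeMgBr (3.5 equiv), THF, 0 °C → rt; H2O work-up
Reagents that add atoms: methylmagnesium bromide, C[Mg]Br
Why: Double Grignard addition to the ester builds the tertiary carbinol; addition should outpace enolisation at the hindered α-centre, which keeps its configuration.

**Step 9**
Reactants: 12 (3S)-3-{[2-methoxy-4-(methoxymethoxy)-6-(triisopropylsilyloxy)phenyl]methyl}-2,6-dimethylhept-5-en-2-ol
Product: 14 (3S)-3-{[3-bromo-2-methoxy-4-(methoxymethoxy)-6-(triisopropylsilyloxy)phenyl]methyl}-2,6-dimethylhept-5-en-2-ol, via dilithio species 13 (not isolated)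
Conditions: n-BuLi (2.3 equiv), THF, 0 °C; BrCl2CCCl2Br, −78 °C; H2O
Reagents that add atoms: 1,2-dibromo-1,1,2,2-tetrachloroethane, BrC(Cl)(Cl)C(Cl)(Cl)Br
Why: Directed ortho-metalation after alkoxide formation: the ring position between OMe and OMOM has two coordinating neighbours, while the other open position is flanked by the bulky, non-coordinating silyl ether, and the aryllithium is then brominated.

**Step 10**
Reactants: 14 (3S)-3-{[3-bromo-2-methoxy-4-(methoxymethoxy)-6-(triisopropylsilyloxy)phenyl]methyl}-2,6-dimethylhept-5-en-2-ol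
Product: 15 2-bromo-4-[(2S)-2-(2-hydroxypropan-2-yl)-5-methylhex-4-en-1-yl]-3-methoxy-5-(triisopropylsilyloxy)phenol
Conditions: PPTS (cat.), MeOH, reflux
Reagents that add atoms: none
Why: Acid-catalysed acetal exchange removes the aryl MOM group under conditions weak enough to spare the tertiary alcohol, the prenyl alkene and the silyl ether.

**Step 11**
Reactants: 16 2,4-dihydroxybenzoic acid
Product: 18 2,4-bis(tert-butyldimethylsilyloxy)benzoic acid, via tris-silyl compound 17 (not isolated)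
Conditions: TBSCl (3.3 equiv), imidazole, DMF, rt; AcOH/H2O/THF, rt
Reagents that add atoms: tert-butyldimethylsilyl chloride, CC(C)(C)[Si](C)(C)Cl
Why: Exhaustive silylation followed by selective hydrolysis of the much more labile silyl ester.

**Step 12**
Reactants: 18 2,4-bis(tert-butyldimethylsilyloxy)benzoic acid; 15 2-bromo-4-[(2S)-2-(2-hydroxypropan-2-yl)-5-methylhex-4-en-1-yl]-3-methoxy-5-(triisopropylsilyloxy)phenol
Product: 20 2-bromo-4-[(2S)-2-(2-hydroxypropan-2-yl)-5-methylhex-4-en-1-yl]-3-methoxy-5-(triisopropylsilyloxy)phenyl 2,4-bis(tert-butyldimethylsilyloxy)benzoate, via acid chloride 19 (not isolated)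
Conditions: Me2C=C(Cl)NMe2, CH2Cl2, rt; 15, Et3N, DMAP (cat.), 0 °C → rt
Reagents that add atoms: none
Why: Neutral acid chloride formation with the α-chloroenamine followed by DMAP-catalysed acylation of the phenol; the tertiary alcohol is too hindered to compete.

**Step 13**
Reactants: 20 2-bromo-4-[(2S)-2-(2-hydroxypropan-2-yl)-5-methylhex-4-en-1-yl]-3-methoxy-5-(triisopropylsilyloxy)phenyl 2,4-bis(tert-butyldimethylsilyloxy)benzoate
Product: 21 (3S)-3-{[3-bromo-4-({1-[2,4-bis(tert-butyldimethylsilyloxy)phenyl]ethenyl}oxy)-2-methoxy-6-(triisopropylsilyloxy)phenyl]methyl}-2,6-dimethylhept-5-en-2-ol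
Conditions: Cp2TiMe2 (3 equiv), toluene, 70 °C, dark
Reagents that add atoms: dimethyltitanocene, [CH3-].[CH3-].[Ti+4].c1cc[cH-]c1.c1cc[cH-]c1
Why: Petasis methylenation converts the aryl ester into the aryl 1-arylvinyl ether by carbonyl/titanium-methylidene exchange under non-acidic conditions that the enol ether survives.

**Step 14**
Reactants: 21 (3S)-3-{[3-bromo-4-({1-[2,4-bis(tert-butyldimethylsilyloxy)phenyl]ethenyl}oxy)-2-methoxy-6-(triisopropylsilyloxy)phenyl]methyl}-2,6-dimethylhept-5-en-2-ol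
Product: 23 2-({1-[2,4-bis(tert-butyldimethylsilyloxy)phenyl]ethenyl}oxy)-5-[(2S)-2-(2-hydroxypropan-2-yl)-5-methylhex-4-en-1-yl]-6-methoxy-4-(triisopropylsilyloxy)benzaldehyde, via aryllithium 22 (not isolated)
Conditions: t-BuLi (3.1 equiv), THF, −78 °C; DMF; H2O
Reagents that add atoms: N,N-dimethylformamide, CN(C)C=O
Why: Bromine–lithium exchange at low temperature followed by Bouveault formylation installs the C4 carbon at the aldehyde level only after the aldehyde-incompatible methylenation is done.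

**Step 15**
Reactants: 23 2-({1-[2,4-bis(tert-butyldimethylsilyloxy)phenyl]ethenyl}oxy)-5-[(2S)-2-(2-hydroxypropan-2-yl)-5-methylhex-4-en-1-yl]-6-methoxy-4-(triisopropylsilyloxy)benzaldehyde
Product: 24 (2S)-2-[2,4-bis(tert-butyldimethylsilyloxy)phenyl]-6-[(2S)-2-(2-hydroxypropan-2-yl)-5-methylhex-4-en-1-yl]-5-methoxy-7-(triisopropylsilyloxy)-2,3-dihydro-4H-chromen-4-one
Conditions: [Rh(cod)Cl]2 (2.5 mol %), DTBM-SEGPHOS (5.5 mol %, whichever enantiomer gives 2S in ring C), NaB[3,5-(CF3)2C6H3]4 (6 mol %), 1,4-dioxane, 60 °C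
Reagents that add atoms: none
Why: Proposed new method: cationic monovalent rhodium inserts into the formyl C–H bond to give an acyl hydride of trivalent rhodium, the enol ether C2=C3 binds, the hydride migrates to C2, and the primary alkyl at C3 couples with the acyl carbon by reductive elimination to form C3–C4. The closest known reaction type is the rhodium–bisphosphine-catalysed enantioselective endo-hydroacylation of ortho-allylbenzaldehydes carrying 1,1-disubstituted alkenes to 3-substituted tetralones (and of 4-substituted pent-4-enals and 2-(1-substituted vinyl)benzaldehydes to five-membered ketones); here oxygen replaces the benzylic CH2, which has not been shown. Ring C closes in a 6-endo-trig mode with respect to the alkene, through a seven-membered acyl–alkyl rhodacycle. The new stereocentre C2 is set in the hydride-migration step by the chiral bisphosphine, which selects the alkene face; the remote side-chain centre has no influence, so this is catalyst control. The step needs regioselectivity for C3 over C2 (the 5-exo path to a 2-aryl-2-methylbenzofuran-3-one would need a tertiary alkyl–rhodium and reductive elimination at a quaternary carbon, which the 1,1-disubstitution disfavours) and it needs insertion to outrun decarbonylation, which chelation of the acyl hydride by the C5 methoxy or the ring ether oxygen should secure. The trisubstituted side-chain alkene is too hindered to compete.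

**Step 16**
Reactants: 24 (2S)-2-[2,4-bis(tert-butyldimethylsilyloxy)phenyl]-6-[(2S)-2-(2-hydroxypropan-2-yl)-5-methylhex-4-en-1-yl]-5-methoxy-7-(triisopropylsilyloxy)-2,3-dihydro-4H-chromen-4-one
Product: 25 (2S)-2-(2,4-dihydroxyphenyl)-7-hydroxy-6-[(2S)-2-(2-hydroxypropan-2-yl)-5-methylhex-4-en-1-yl]-5-methoxy-2,3-dihydro-4H-chromen-4-one (CNP0298187.1)
Conditions: Bu4NF (3.5 equiv), AcOH (3.5 equiv), THF, 0 °C
Reagents that add atoms: none
Why: Fluoride-mediated cleavage of the three aryl silyl ethers, buffered with acetic acid so that no free phenoxide can open ring C and erode C2, and without acid that would cyclise the tertiary alcohol.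

**Compound list**
1 | 2,4-dihydroxy-6-methoxybenzaldehyde | COc1cc(O)cc(O)c1C=O | starting material
2 | 2-hydroxy-6-methoxy-4-(methoxymethoxy)benzaldehyde | COCOc1cc(O)c(C=O)c(OC)c1 | intermediate
3 | 2-methoxy-4-(methoxymethoxy)-6-(triisopropylsilyloxy)benzaldehyde | COCOc1cc(O[Si](C(C)C)(C(C)C)C(C)C)c(C=O)c(OC)c1 | intermediate
4 | (4S)-4-benzyl-3-(chloroacetyl)-1,3-oxazolidin-2-one | ClCC(=O)N1[C@@H](Cc2ccccc2)COC1=O | starting material
5 | diethyl {2-[(4S)-4-benzyl-2-oxo-1,3-oxazolidin-3-yl]-2-oxoethyl}phosphonate | CCOP(=O)(OCC)CC(=O)N1[C@@H](Cc2ccccc2)COC1=O | intermediate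
6 | (4S)-4-benzyl-3-{(2E)-3-[2-methoxy-4-(methoxymethoxy)-6-(triisopropylsilyloxy)phenyl]prop-2-enoyl}-1,3-oxazolidin-2-one | COCOc1cc(O[Si](C(C)C)(C(C)C)C(C)C)c(/C=C/C(=O)N2[C@@H](Cc3ccccc3)COC2=O)c(OC)c1 | intermediate
7 | (4S)-4-benzyl-3-{3-[2-methoxy-4-(methoxymethoxy)-6-(triisopropylsilyloxy)phenyl]propanoyl}-1,3-oxazolidin-2-one | COCOc1cc(O[Si](C(C)C)(C(C)C)C(C)C)c(CCC(=O)N2[C@@H](Cc3ccccc3)COC2=O)c(OC)c1 | intermediate
8 | sodium Z-enolate of 7 (not isolated) | COCOc1cc(O[Si](C(C)C)(C(C)C)C(C)C)c(C/C=C(\[O-])N2[C@@H](Cc3ccccc3)COC2=O)c(OC)c1.[Na+] | intermediate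
9 | (4S)-4-benzyl-3-[(2S)-2-{[2-methoxy-4-(methoxymethoxy)-6-(triisopropylsilyloxy)phenyl]methyl}-5-methylhex-4-enoyl]-1,3-oxazolidin-2-one | COCOc1cc(O[Si](C(C)C)(C(C)C)C(C)C)c(C[C@H](CC=C(C)C)C(=O)N2[C@@H](Cc3ccccc3)COC2=O)c(OC)c1 | intermediate
10 | methyl (2S)-2-{[2-methoxy-4-(methoxymethoxy)-6-(triisopropylsilyloxy)phenyl]methyl}-5-methylhex-4-enoate | COCOc1cc(O[Si](C(C)C)(C(C)C)C(C)C)c(C[C@H](CC=C(C)C)C(=O)OC)c(OC)c1 | intermediate
11 | (3S)-3-{[2-methoxy-4-(methoxymethoxy)-6-(triisopropylsilyloxy)phenyl]methyl}-6-methylhept-5-en-2-one (not isolated) | COCOc1cc(O[Si](C(C)C)(C(C)C)C(C)C)c(C[C@H](CC=C(C)C)C(C)=O)c(OC)c1 | intermediate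
12 | (3S)-3-{[2-methoxy-4-(methoxymethoxy)-6-(triisopropylsilyloxy)phenyl]methyl}-2,6-dimethylhept-5-en-2-ol | COCOc1cc(O[Si](C(C)C)(C(C)C)C(C)C)c(C[C@H](CC=C(C)C)C(C)(C)O)c(OC)c1 | intermediate
13 | dilithio species of 12, aryllithium between OMe and OMOM plus lithium alkoxide (not isolated) | COCOc1cc(O[Si](C(C)C)(C(C)C)C(C)C)c(C[C@H](CC=C(C)C)C(C)(C)O[Li])c(OC)c1[Li] | intermediate
14 | (3S)-3-{[3-bromo-2-methoxy-4-(methoxymethoxy)-6-(triisopropylsilyloxy)phenyl]methyl}-2,6-dimethylhept-5-en-2-ol | COCOc1cc(O[Si](C(C)C)(C(C)C)C(C)C)c(C[C@H](CC=C(C)C)C(C)(C)O)c(OC)c1Br | intermediate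
15 | 2-bromo-4-[(2S)-2-(2-hydroxypropan-2-yl)-5-methylhex-4-en-1-yl]-3-methoxy-5-(triisopropylsilyloxy)phenol | Oc1cc(O[Si](C(C)C)(C(C)C)C(C)C)c(C[C@H](CC=C(C)C)C(C)(C)O)c(OC)c1Br | intermediate
16 | 2,4-dihydroxybenzoic acid | O=C(O)c1ccc(O)cc1O | starting material
17 | tert-butyldimethylsilyl 2,4-bis(tert-butyldimethylsilyloxy)benzoate (not isolated) | CC(C)(C)[Si](C)(C)OC(=O)c1ccc(O[Si](C)(C)C(C)(C)C)cc1O[Si](C)(C)C(C)(C)C | intermediate
18 | 2,4-bis(tert-butyldimethylsilyloxy)benzoic acid | O=C(O)c1ccc(O[Si](C)(C)C(C)(C)C)cc1O[Si](C)(C)C(C)(C)C | intermediate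
19 | 2,4-bis(tert-butyldimethylsilyloxy)benzoyl chloride (not isolated) | O=C(Cl)c1ccc(O[Si](C)(C)C(C)(C)C)cc1O[Si](C)(C)C(C)(C)C | intermediate
20 | 2-bromo-4-[(2S)-2-(2-hydroxypropan-2-yl)-5-methylhex-4-en-1-yl]-3-methoxy-5-(triisopropylsilyloxy)phenyl 2,4-bis(tert-butyldimethylsilyloxy)benzoate | O=C(Oc1cc(O[Si](C(C)C)(C(C)C)C(C)C)c(C[C@H](CC=C(C)C)C(C)(C)O)c(OC)c1Br)c1ccc(O[Si](C)(C)C(C)(C)C)cc1O[Si](C)(C)C(C)(C)C | intermediate
21 | (3S)-3-{[3-bromo-4-({1-[2,4-bis(tert-butyldimethylsilyloxy)phenyl]ethenyl}oxy)-2-methoxy-6-(triisopropylsilyloxy)phenyl]methyl}-2,6-dimethylhept-5-en-2-ol | C=C(Oc1cc(O[Si](C(C)C)(C(C)C)C(C)C)c(C[C@H](CC=C(C)C)C(C)(C)O)c(OC)c1Br)c1ccc(O[Si](C)(C)C(C)(C)C)cc1O[Si](C)(C)C(C)(C)C | intermediate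
22 | aryllithium from 21, lithium in place of bromine plus lithium alkoxide (not isolated) | C=C(Oc1cc(O[Si](C(C)C)(C(C)C)C(C)C)c(C[C@H](CC=C(C)C)C(C)(C)O[Li])c(OC)c1[Li])c1ccc(O[Si](C)(C)C(C)(C)C)cc1O[Si](C)(C)C(C)(C)C | intermediate
23 | 2-({1-[2,4-bis(tert-butyldimethylsilyloxy)phenyl]ethenyl}oxy)-5-[(2S)-2-(2-hydroxypropan-2-yl)-5-methylhex-4-en-1-yl]-6-methoxy-4-(triisopropylsilyloxy)benzaldehyde | C=C(Oc1cc(O[Si](C(C)C)(C(C)C)C(C)C)c(C[C@H](CC=C(C)C)C(C)(C)O)c(OC)c1C=O)c1ccc(O[Si](C)(C)C(C)(C)C)cc1O[Si](C)(C)C(C)(C)C | intermediate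
24 | (2S)-2-[2,4-bis(tert-butyldimethylsilyloxy)phenyl]-6-[(2S)-2-(2-hydroxypropan-2-yl)-5-methylhex-4-en-1-yl]-5-methoxy-7-(triisopropylsilyloxy)-2,3-dihydro-4H-chromen-4-one | COc1c(C[C@H](CC=C(C)C)C(C)(C)O)c(O[Si](C(C)C)(C(C)C)C(C)C)cc2c1C(=O)C[C@@H](c1ccc(O[Si](C)(C)C(C)(C)C)cc1O[Si](C)(C)C(C)(C)C)O2 | intermediate
25 | (2S)-2-(2,4-dihydroxyphenyl)-7-hydroxy-6-[(2S)-2-(2-hydroxypropan-2-yl)-5-methylhex-4-en-1-yl]-5-methoxy-2,3-dihydro-4H-chromen-4-one | COc1c(C[C@H](CC=C(C)C)C(C)(C)O)c(O)cc2c1C(=O)C[C@@H](c1ccc(O)cc1O)O2 | target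

**Totals**
Total step count: 16. Longest linear sequence: 14 steps (from 1 through steps 1, 2, 4–10 and 12–16).

**Steps most likely to fail**

1. Step 15 (proposed new method). The acyl rhodium hydride may lose CO before the hindered enol ether inserts. The hydride may go to C3 and close the five-membered ring. The Lewis-acidic cation may trigger Prins-type attack of the enol ether on the aldehyde. Facial selectivity may be poor.
   The fallback uses known chemistry, sets out from bromophenol 15 and comes back to the route at target 25; it still closes ring C through C3–C4.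
   - Commercial (E)-2,4-dihydroxycinnamic acid is persilylated (TBSCl, imidazole, DMF) to tert-butyldimethylsilyl (2E)-3-[2,4-bis(tert-butyldimethylsilyloxy)phenyl]prop-2-enoate F1.
   - F1 is reduced with i-Bu2AlH (CH2Cl2, −78 °C) to (2E)-3-[2,4-bis(tert-butyldimethylsilyloxy)phenyl]prop-2-en-1-ol F2.
   - F2 is acylated with methyl chloroformate/pyridine to (2E)-3-[2,4-bis(tert-butyldimethylsilyloxy)phenyl]prop-2-en-1-yl methyl carbonate F3.
   - Bromophenol 15 is treated with t-BuLi (THF, −78 °C) and then N-methoxy-N-methylacetamide to give 1-{6-hydroxy-3-[(2S)-2-(2-hydroxypropan-2-yl)-5-methylhex-4-en-1-yl]-2-methoxy-4-(triisopropylsilyloxy)phenyl}ethanone F4.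
   - Iridium-catalysed enantioselective allylic etherification of the lithium phenoxide of F4 with F3 ([Ir(cod)Cl]2, binaphthol-derived phosphoramidite with a bis[1-(2-methoxyphenyl)ethyl]amino group, THF, 50 °C) should give the branched ether 1-{6-({(1S)-1-[2,4-bis(tert-butyldimethylsilyloxy)phenyl]prop-2-en-1-yl}oxy)-3-[(2S)-2-(2-hydroxypropan-2-yl)-5-methylhex-4-en-1-yl]-2-methoxy-4-(triisopropylsilyloxy)phenyl}ethanone F5, with C2 already set.
   - Kinetic enolisation and O-silylation (LiN(SiMe3)2, TESCl, THF, −78 °C) gives the triethylsilyl enol ether of F5, F6.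
   - Ring-closing metathesis between the silyl enol ether and the vinyl group (second-generation Hoveyda–Grubbs catalyst RuCl2(H2IMes)(=CH-C6H4-2-OiPr), toluene, 80 °C) should close ring C as a C3=C4 double bond, giving (2S)-2-[2,4-bis(tert-butyldimethylsilyloxy)phenyl]-6-[(2S)-2-(2-hydroxypropan-2-yl)-5-methylhex-4-en-1-yl]-5-methoxy-4-(triethylsilyloxy)-7-(triisopropylsilyloxy)-2H-chromene F7.
   - The conditions of step 16 (Bu4NF/AcOH, THF, 0 °C → rt) then remove all silyl groups, the enol ether becoming the C4 ketone, to give 25.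

2. Step 13. The titanium methylidene may fail to reach an ester carbonyl flanked by an ortho-bromo aryloxy group and an ortho-silyloxy aryl group, and the acid-labile enol ether may hydrolyse during isolation.
   The fallback sets out from bromophenol 15 and comes back at enol ether 21; it makes the aryl–O–vinyl bond directly.
   - Commercial 2′,4′-dihydroxyacetophenone is silylated (TBSCl, imidazole, DMF) to 1-[2,4-bis(tert-butyldimethylsilyloxy)phenyl]ethanone F8.
   - F8 is converted with (PhO)3P/Br2/Et3N (CH2Cl2, −60 °C → rt) into the vinyl bromide 1-(1-bromoethenyl)-2,4-bis(tert-butyldimethylsilyloxy)benzene F9.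
   - Ullmann-type O-vinylation of 15 with F9 (CuI, N,N-dimethylglycine, Cs2CO3, 1,4-dioxane, 80 °C) should give 21; the hindered, electron-rich aryl bromide of 15 should not react under these conditions.

3. Step 14. The ortho-lithiated aryl vinyl ether may add to its own enol ether or be protonated before it meets DMF, and excess t-BuLi may attack the aryl silyl ethers.
   The fallback sets out from 21 and comes back at aldehyde 23 without an organolithium: palladium-catalysed reductive carbonylation of the aryl bromide (Pd(OAc)2, di(1-adamantyl)-n-butylphosphine, CO/H2 1:1, TMEDA, toluene, 100 °C), which makes no new isolated compound.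

**Further compounds**
F1 | step 15 | tert-butyldimethylsilyl (2E)-3-[2,4-bis(tert-butyldimethylsilyloxy)phenyl]prop-2-enoate | CC(C)(C)[Si](C)(C)OC(=O)/C=C/c1ccc(O[Si](C)(C)C(C)(C)C)cc1O[Si](C)(C)C(C)(C)C
F2 | step 15 | (2E)-3-[2,4-bis(tert-butyldimethylsilyloxy)phenyl]prop-2-en-1-ol | OC/C=C/c1ccc(O[Si](C)(C)C(C)(C)C)cc1O[Si](C)(C)C(C)(C)C
F3 | step 15 | (2E)-3-[2,4-bis(tert-butyldimethylsilyloxy)phenyl]prop-2-en-1-yl methyl carbonate | COC(=O)OC/C=C/c1ccc(O[Si](C)(C)C(C)(C)C)cc1O[Si](C)(C)C(C)(C)C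
F4 | step 15 | 1-{6-hydroxy-3-[(2S)-2-(2-hydroxypropan-2-yl)-5-methylhex-4-en-1-yl]-2-methoxy-4-(triisopropylsilyloxy)phenyl}ethanone | CC(=O)c1c(O)cc(O[Si](C(C)C)(C(C)C)C(C)C)c(C[C@H](CC=C(C)C)C(C)(C)O)c1OC
F5 | step 15 | 1-{6-({(1S)-1-[2,4-bis(tert-butyldimethylsilyloxy)phenyl]prop-2-en-1-yl}oxy)-3-[(2S)-2-(2-hydroxypropan-2-yl)-5-methylhex-4-en-1-yl]-2-methoxy-4-(triisopropylsilyloxy)phenyl}ethanone | CC(=O)c1c(O[C@@H](C=C)c2ccc(O[Si](C)(C)C(C)(C)C)cc2O[Si](C)(C)C(C)(C)C)cc(O[Si](C(C)C)(C(C)C)C(C)C)c(C[C@H](CC=C(C)C)C(C)(C)O)c1OC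
F6 | step 15 | triethylsilyl enol ether of F5 | C=C(O[Si](CC)(CC)CC)c1c(O[C@@H](C=C)c2ccc(O[Si](C)(C)C(C)(C)C)cc2O[Si](C)(C)C(C)(C)C)cc(O[Si](C(C)C)(C(C)C)C(C)C)c(C[C@H](CC=C(C)C)C(C)(C)O)c1OC
F7 | step 15 | (2S)-2-[2,4-bis(tert-butyldimethylsilyloxy)phenyl]-6-[(2S)-2-(2-hydroxypropan-2-yl)-5-methylhex-4-en-1-yl]-5-methoxy-4-(triethylsilyloxy)-7-(triisopropylsilyloxy)-2H-chromene | COc1c(C[C@H](CC=C(C)C)C(C)(C)O)c(O[Si](C(C)C)(C(C)C)C(C)C)cc2c1C(O[Si](CC)(CC)CC)=C[C@@H](c1ccc(O[Si](C)(C)C(C)(C)C)cc1O[Si](C)(C)C(C)(C)C)O2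
F8 | step 13 | 1-[2,4-bis(tert-butyldimethylsilyloxy)phenyl]ethanone | CC(=O)c1ccc(O[Si](C)(C)C(C)(C)C)cc1O[Si](C)(C)C(C)(C)C
F9 | step 13 | 1-(1-bromoethenyl)-2,4-bis(tert-butyldimethylsilyloxy)benzene | C=C(Br)c1ccc(O[Si](C)(C)C(C)(C)C)cc1O[Si](C)(C)C(C)(C)C
F0 | step 14 | none | none
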